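The readings stem from a simulated flask for substances that don't exist, and the scatter is random.

- 6 questions come down to 3 numbers: how much electrophile is left in each flask at 1.0 h. In both earlier runs electrophile and product add up close to the charge, so I read the loss of electrophile as one-to-one conversion.

the same everywhere: electrophile 10 mM; gas 0.35 mM (held)

|  | nucleophile | remark | time |
|---|---|---|---|
| grey | 10 mM | run made earlier |  |
| ochre | 24 mM | run made earlier |  |
| north-east | 20.0 mM |  | 1.0 h |
| south | 14.0 mM |  | 1.0 h |
| east | 9.00 mM |  | 1.0 h |

| run | time / min | electrophile / % | product / % |
|---|---|---|---|
| grey | 4.00 | 92.0 | 7.2 |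
| grey | 10.0 | 85.2 | 15.1 |
| grey | 20.0 | 76.1 | 24.8 |
| grey | 30.0 | 69.0 | 33.8 |
| grey | 40.0 | 63.1 | 36.6 |
| ochre | 8.00 | 71.4 | 28.5 |
| ochre | 15.0 | 57.0 | 41.7 |
| ochre | 25.0 | 42.6 | 59.0 |
| ochre | 30.0 | 39.0 | 64.1 |
| ochre | 40.0 | 29.1 | 68.8 |

(each reading ± 1 percentage point)

1. which of these there is most of at the end, counted by the electrophile in it, north-east (electrophile / product)
2. which of these there is most of at the end, counted by the electrophile in it, south (electrophile / product)
3. which of these there is most of at the end, counted by the electrophile in it, east (electrophile / product)
4. how much there is at the end of the one of these that leads, in percent of the electrophile charged: north-east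
5. how much there is at the end of the one of these that leads, in percent of the electrophile charged: south
6. how much there is at the end of the one of these that leads, in percent of the electrophile charged: east

- Let e be the fraction of electrophile left and n the nucleophile charged per electrophile charged. If the rate follows electrophile times nucleophile, each reading gives a second-order clock X = ln[(n − 1 + e)/(n·e)]/(n − 1), which becomes X = 1/e − 1 at n = 1. At this electrophile charge and held gas, flasks should then show one X at one time.
- First way: the grey run reads 0.314 at 20.0 min and 0.585 at 40.0 min, and carrying that slope on to 1.0 h gives 0.856.
- Second way: the ochre run reads 0.414 at 25.0 min and 0.632 at 40.0 min, which extrapolates to 0.921.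
- The ways part, and I suspect the last ochre reading: its electrophile and product add to 97.9%, which is 2.1 percentage points short against a scatter of 1 point, and the extrapolation magnifies that reading.
- So in both runs I take e as the average of the electrophile reading and the charge minus the product reading. Grey then gives 0.840 and ochre 0.859, a gap smaller than before.
- I carry their average, the second-order clock at 1.0 h, 0.849. It gives product 72.8% in north-east and 58.6% in south. East, with nucleophile as limiting reagent at 0.900 equivalents, keeps electrophile in the lead at 57.7%.
- The forecast says “Extrapolating gives X(60) ≈ 0.86”, against my 0.849. It names product at 73% for north-east, product at 59% for south and electrophile at 57.4% for east.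
- The flask gives product at 72.5% in north-east, product at 57.4% in south and electrophile at 58.9% in east. South stands 1.9 points above the low end of the forecast's range.

    acid set free + free base ⇌ salt of the base, settled at all times (K = 1.80 × 10⁶ /M)
    nucleophile + acid set free ⇌ protonated nucleophile, settled at all times (K = 2.10 × 10⁵ /M)
    gas ⇌ free base, rate k3*(csat - [free base]) (kL = 0.150 /min)
    electrophile + nucleophile → acid set free + product (k = 2.00 /M/min)

- Read back from the electrophile in south, the clock stands at 0.814, less than 0.849. In south, the product-forming step reaches the mid-point of its turnover up to 1.0 h at 0.258 h, earlier than the 0.455 h of gas crossing to free base.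
- A neighbour flask is south with 0.350 equiv of nucleophile at the same electrophile charge, so 0.849 leaves electrophile at 81.4%. The computed neighbour holds electrophile 80.9% and product 19.1%.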